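**Plan**
- Retrosynthetic cuts, in order: the MOM group on ring B; the C8–prenyl bond (back to the O5 prenyl ether); the pyran ring at C4–C4a (back to the O8a 2‑methylbut‑3‑yn‑2‑yl ether); the diketone (back to the deoxybenzoin CH2); the ring A–acyl bond (back to 5‑methoxyresorcinol and 4‑hydroxyphenylacetic acid).
- Forward: rings A and B are joined by Friedel–Crafts acylation, O8a is tethered to the alkyne, the CH2 is oxidised to the diketone, the pyran ring is closed thermally, the prenyl group is moved from O5 to C8, and ring B is deprotected.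
- Enabling feature: ring A is a phloroglucinol with an acyl group at C6. The oxygen para to the acyl (O8a) is the most acidic and takes the propargyl tether selectively. The O5–H···O=C hydrogen bond steers the sigmatropic shift to C4a. The finished pyran then makes C4a quaternary, so the later prenyl migration can only end at C8.
- Stereochemistry: the target has no stereocentre; the C3=C4 double bond is cis by ring constraint, so nothing has to be set.

Key step: step 5

Remark: chromene numbering of the target (O1, C2, C3, C4, C4a, C5 to C8, C8a) is used for ring positions in all intermediates; the 2‑hydroxybenzil intermediates are assumed to react in the open diketone form, as the target is drawn.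

**Step 1**
Reactants: 1 5‑methoxyresorcinol; 2 4‑hydroxyphenylacetic acid
Product: 3 1-(2,4-dihydroxy-6-methoxyphenyl)-2-(4-hydroxyphenyl)ethan-1-one
Conditions: BF3·OEt2 (solvent), 85 °C; then aq. NaOAc
Reagents that add atoms: none
Why: BF3‑mediated Friedel–Crafts (Nencki‑type) acylation of the resorcinol ring by the arylacetic acid should go mainly to C4 of 1 (ortho to one hydroxyl and para to the other, two equivalent sites) to give the hydrogen‑bonded 2‑hydroxyaryl ketone, while the less electron‑rich monophenol ring of 2 is not C‑acylated.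

**Step 2**
Reactants: 3 1-(2,4-dihydroxy-6-methoxyphenyl)-2-(4-hydroxyphenyl)ethan-1-one; 4 3‑chloro‑3‑methylbut‑1‑yne
Product: 5 1-{2-hydroxy-6-methoxy-4-[(2-methylbut-3-yn-2-yl)oxy]phenyl}-2-(4-hydroxyphenyl)ethan-1-one
Conditions: DBU (1.05 equiv), CuCl2 (1 mol %), MeCN, 0 °C
Reagents that add atoms: none
Why: Copper‑catalysed propargylic etherification of a phenoxide with a tertiary propargyl chloride should alkylate only the most acidic hydroxyl, the one para to the ketone (a vinylogous acid), because with one equivalent of DBU the hydrogen‑bonded ortho hydroxyl and the far less acidic ring B phenol stay protonated.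

**Step 3**
Reactants: 5 1-{2-hydroxy-6-methoxy-4-[(2-methylbut-3-yn-2-yl)oxy]phenyl}-2-(4-hydroxyphenyl)ethan-1-one
Product: 6 1-{2-hydroxy-6-methoxy-4-[(2-methylbut-3-yn-2-yl)oxy]phenyl}-2-[4-(methoxymethoxy)phenyl]ethan-1-one
Conditions: MOMCl, i‑Pr2NEt, CH2Cl2, 0 °C to rt
Reagents that add atoms: chloromethyl methyl ether (MOMCl), COCCl
Why: O‑alkylation with MOMCl under mild amine base (Williamson type) should protect the free ring B phenol only, since the remaining ring A hydroxyl is held in the six‑membered hydrogen bond to the ketone and is unreactive under these conditions.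

**Step 4**
Reactants: 6 1-{2-hydroxy-6-methoxy-4-[(2-methylbut-3-yn-2-yl)oxy]phenyl}-2-[4-(methoxymethoxy)phenyl]ethan-1-one
Product: 7 1-{2-hydroxy-6-methoxy-4-[(2-methylbut-3-yn-2-yl)oxy]phenyl}-2-[4-(methoxymethoxy)phenyl]ethane-1,2-dione
Conditions: SeO2, pyridine, 95 °C
Reagents that add atoms: selenium dioxide, O=[Se]=O
Why: Riley oxidation of the doubly activated methylene (benzylic and alpha to the ketone) should give the 1,2‑diketone; the substrate has no C=C bond and the alkyne has no propargylic hydrogen, so allylic or propargylic oxidation cannot compete, and the basic medium spares the MOM ether.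

**Step 5**
Reactants: 7 1-{2-hydroxy-6-methoxy-4-[(2-methylbut-3-yn-2-yl)oxy]phenyl}-2-[4-(methoxymethoxy)phenyl]ethane-1,2-dione
Product: 11 1-(5-hydroxy-7-methoxy-2,2-dimethyl-2H-chromen-6-yl)-2-[4-(methoxymethoxy)phenyl]ethane-1,2-dione, via allenyl dienone 8 (not isolated), via allenylphenol 9 (not isolated), via ortho-quinone methide 10 (not isolated)
Conditions: o‑xylene, 145 °C, Ar
Reagents that add atoms: none
Why: On heating, the O8a‑bound 2‑methylbut‑3‑yn‑2‑yl group should undergo an aromatic propargyl Claisen [3,3] shift that forms the C4–C4a bond (allenyl dienone 8), enolisation gives allenylphenol 9, a [1,5]‑hydrogen shift from O8a–H to the central allene carbon gives the ortho‑quinone methide 10, and oxa‑6π electrocyclisation rejoins O8a (now O1) to C2, so that relative to 7 the pyran ring is closed with C4–C4a as the one new sigma bond. The closest known reaction type is the thermal conversion of aryl 1,1‑dimethylpropargyl ethers into 2,2‑dimethyl‑2H‑chromenes, well precedented for 2‑hydroxy‑4‑(propargyloxy)aryl ketones and aldehydes. The pyran ring is closed through a six‑membered cyclic [3,3] transition state at the alkyne terminus followed by a thermal disrotatory 6π electrocyclisation of the (Z)‑oxatriene. No stereocentre results, since C2 carries two methyl groups and the sp3 carbon C4a of 8 is planarised on enolisation. The step needs site selectivity between the two carbons ortho to the ether oxygen (C4a versus C8) and between the two oxygens flanking C4a: the O5–H···O=C hydrogen bond of the ortho‑hydroxyaryl ketone fixes double‑bond character in C4a–C8a and so steers the shift to C4a, and the same hydrogen bond keeps O5–H out of the hydrogen shift so that the ring closes on O8a. The gem‑dimethyl group lowers the barrier enough that refluxing xylene should suffice, conditions that leave the diketone, the MOM ether and the methyl ether untouched.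

**Step 6**
Reactants: 11 1-(5-hydroxy-7-methoxy-2,2-dimethyl-2H-chromen-6-yl)-2-[4-(methoxymethoxy)phenyl]ethane-1,2-dione; 12 1‑bromo‑3‑methylbut‑2‑ene (prenyl bromide)
Product: 13 1-{7-methoxy-2,2-dimethyl-5-[(3-methylbut-2-en-1-yl)oxy]-2H-chromen-6-yl}-2-[4-(methoxymethoxy)phenyl]ethane-1,2-dione
Conditions: K2CO3, DMF, 50 °C
Reagents that add atoms: none
Why: Williamson O‑alkylation of the potassium phenoxide of the C5 hydroxyl, the only acidic site left, should be clean because the diketone has no enolisable hydrogen and C‑alkylation alpha to a carbonyl is therefore impossible.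

**Step 7**
Reactants: 13 1-{7-methoxy-2,2-dimethyl-5-[(3-methylbut-2-en-1-yl)oxy]-2H-chromen-6-yl}-2-[4-(methoxymethoxy)phenyl]ethane-1,2-dione
Product: 16 1-[5-hydroxy-7-methoxy-2,2-dimethyl-8-(3-methylbut-2-en-1-yl)-2H-chromen-6-yl]-2-[4-(methoxymethoxy)phenyl]ethane-1,2-dione, via ortho-dienone 14 (not isolated), via para-dienone 15 (not isolated)
Conditions: N,N‑diethylaniline, 190 °C, Ar
Reagents that add atoms: none
Why: Aromatic para‑Claisen rearrangement (Claisen then Cope, two [3,3] shifts) should apply because both carbons ortho to O5 (C4a and C6) are quaternary, so the ortho‑dienone (shown via C4a; the C6 dienone would converge) cannot enolise and relays the allyl unit to C8, the only ring A carbon bearing hydrogen, where tautomerisation restores the phenol and the double allylic inversion delivers the unbranched 3‑methylbut‑2‑enyl group.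

**Step 8**
Reactants: 16 1-[5-hydroxy-7-methoxy-2,2-dimethyl-8-(3-methylbut-2-en-1-yl)-2H-chromen-6-yl]-2-[4-(methoxymethoxy)phenyl]ethane-1,2-dione
Product: 17 1-[5-hydroxy-7-methoxy-2,2-dimethyl-8-(3-methylbut-2-en-1-yl)-2H-chromen-6-yl]-2-(4-hydroxyphenyl)ethane-1,2-dione
Conditions: HCl (3 M aq), MeOH, 40 °C
Reagents that add atoms: none
Why: Acid‑catalysed acetal exchange with methanol should remove the MOM group without damage, because the C8 prenyl group has no free hydroxyl next to it (O1 is in the ring, O7 is methylated) and so cannot cyclise to a chroman, and the chromene and aryl methyl ether tolerate dilute acid at this temperature.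

**Compound list**
1 | 5‑methoxyresorcinol | COc1cc(O)cc(O)c1 | starting material
2 | 4‑hydroxyphenylacetic acid | OC(=O)Cc1ccc(O)cc1 | starting material
3 | 1-(2,4-dihydroxy-6-methoxyphenyl)-2-(4-hydroxyphenyl)ethan-1-one | COc1cc(O)cc(O)c1C(=O)Cc1ccc(O)cc1 | intermediate
4 | 3‑chloro‑3‑methylbut‑1‑yne | CC(C)(Cl)C#C | starting material
5 | 1-{2-hydroxy-6-methoxy-4-[(2-methylbut-3-yn-2-yl)oxy]phenyl}-2-(4-hydroxyphenyl)ethan-1-one | COc1cc(OC(C)(C)C#C)cc(O)c1C(=O)Cc1ccc(O)cc1 | intermediate
6 | 1-{2-hydroxy-6-methoxy-4-[(2-methylbut-3-yn-2-yl)oxy]phenyl}-2-[4-(methoxymethoxy)phenyl]ethan-1-one | COCOc1ccc(CC(=O)c2c(OC)cc(OC(C)(C)C#C)cc2O)cc1 | intermediate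
7 | 1-{2-hydroxy-6-methoxy-4-[(2-methylbut-3-yn-2-yl)oxy]phenyl}-2-[4-(methoxymethoxy)phenyl]ethane-1,2-dione | COCOc1ccc(C(=O)C(=O)c2c(OC)cc(OC(C)(C)C#C)cc2O)cc1 | intermediate
8 | allenyl dienone (not isolated): 1-[2-hydroxy-6-methoxy-3-(3-methylbuta-1,2-dien-1-yl)-4-oxocyclohexa-1,5-dien-1-yl]-2-[4-(methoxymethoxy)phenyl]ethane-1,2-dione | COCOc1ccc(C(=O)C(=O)C2=C(O)C(C=C=C(C)C)C(=O)C=C2OC)cc1 | intermediate
9 | allenylphenol (not isolated): 1-[2,4-dihydroxy-6-methoxy-3-(3-methylbuta-1,2-dien-1-yl)phenyl]-2-[4-(methoxymethoxy)phenyl]ethane-1,2-dione | COCOc1ccc(C(=O)C(=O)c2c(OC)cc(O)c(C=C=C(C)C)c2O)cc1 | intermediate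
10 | ortho‑quinone methide (not isolated): 1-[2-hydroxy-6-methoxy-3-(3-methylbut-2-en-1-ylidene)-4-oxocyclohexa-1,5-dien-1-yl]-2-[4-(methoxymethoxy)phenyl]ethane-1,2-dione | COCOc1ccc(C(=O)C(=O)C2=C(O)C(=CC=C(C)C)C(=O)C=C2OC)cc1 | intermediate
11 | 1-(5-hydroxy-7-methoxy-2,2-dimethyl-2H-chromen-6-yl)-2-[4-(methoxymethoxy)phenyl]ethane-1,2-dione | COCOc1ccc(C(=O)C(=O)c2c(OC)cc3OC(C)(C)C=Cc3c2O)cc1 | intermediate
12 | 1‑bromo‑3‑methylbut‑2‑ene (prenyl bromide) | CC(C)=CCBr | starting material
13 | 1-{7-methoxy-2,2-dimethyl-5-[(3-methylbut-2-en-1-yl)oxy]-2H-chromen-6-yl}-2-[4-(methoxymethoxy)phenyl]ethane-1,2-dione | COCOc1ccc(C(=O)C(=O)c2c(OC)cc3OC(C)(C)C=Cc3c2OCC=C(C)C)cc1 | intermediate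
14 | ortho‑dienone (not isolated, racemic at C4a): 1-[7-methoxy-2,2-dimethyl-4a-(2-methylbut-3-en-2-yl)-5-oxo-4a,5-dihydro-2H-chromen-6-yl]-2-[4-(methoxymethoxy)phenyl]ethane-1,2-dione | C=CC(C)(C)C12C=CC(C)(C)OC1=CC(OC)=C(C(=O)C(=O)c1ccc(OCOC)cc1)C2=O | intermediate
15 | para‑dienone (not isolated, racemic at C8): 1-[7-methoxy-2,2-dimethyl-8-(3-methylbut-2-en-1-yl)-5-oxo-5,8-dihydro-2H-chromen-6-yl]-2-[4-(methoxymethoxy)phenyl]ethane-1,2-dione | CC(C)=CCC1C(OC)=C(C(=O)C(=O)c2ccc(OCOC)cc2)C(=O)C2=C1OC(C)(C)C=C2 | intermediate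
16 | 1-[5-hydroxy-7-methoxy-2,2-dimethyl-8-(3-methylbut-2-en-1-yl)-2H-chromen-6-yl]-2-[4-(methoxymethoxy)phenyl]ethane-1,2-dione | COCOc1ccc(C(=O)C(=O)c2c(OC)c(CC=C(C)C)c3OC(C)(C)C=Cc3c2O)cc1 | intermediate
17 | 1-[5-hydroxy-7-methoxy-2,2-dimethyl-8-(3-methylbut-2-en-1-yl)-2H-chromen-6-yl]-2-(4-hydroxyphenyl)ethane-1,2-dione | COc1c(CC=C(C)C)c2c(c(O)c1C(=O)C(=O)c1ccc(O)cc1)C=CC(C)(C)O2 | target

Total steps: 8. Longest linear sequence: 8 steps (1 to 17).

**Steps most likely to fail**

Step 5. The [3,3] shift may go in part to the other ortho carbon (C8, next to the methoxy‑bearing C7) if the hydrogen bond does not discriminate enough, which would fuse the pyran on the wrong side. The fallback sets out from 3 and comes back at 17; it puts the prenyl group on that carbon first, so that only C4a is free when the pyran is annulated.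
- 3 is treated with MOMCl and i‑Pr2NEt (2.2 equiv) to give 1-[2-hydroxy-6-methoxy-4-(methoxymethoxy)phenyl]-2-[4-(methoxymethoxy)phenyl]ethan-1-one F1.
- SeO2 in pyridine oxidises the methylene to give 1-[2-hydroxy-6-methoxy-4-(methoxymethoxy)phenyl]-2-[4-(methoxymethoxy)phenyl]ethane-1,2-dione F2.
- 12 with K2CO3 in DMF gives the prenyl ether 1-{2-methoxy-4-(methoxymethoxy)-6-[(3-methylbut-2-en-1-yl)oxy]phenyl}-2-[4-(methoxymethoxy)phenyl]ethane-1,2-dione F3.
- Heating in N,N‑diethylaniline at 190 °C should move the prenyl group by Claisen then Cope shift to the carbon para to the liberated hydroxyl, giving 1-[6-hydroxy-2-methoxy-4-(methoxymethoxy)-3-(3-methylbut-2-en-1-yl)phenyl]-2-[4-(methoxymethoxy)phenyl]ethane-1,2-dione F4.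
- HCl in MeOH removes both MOM groups to give 1-[4,6-dihydroxy-2-methoxy-3-(3-methylbut-2-en-1-yl)phenyl]-2-(4-hydroxyphenyl)ethane-1,2-dione F5.
- 3‑Methylbut‑2‑enal in pyridine at 120 °C should then give 17 by ortho C‑hydroxyalkylation at the one free ring A carbon, dehydration to the ortho‑quinone methide and oxa‑6π closure on the oxygen that is not hydrogen‑bonded.

Step 7. With both ortho carbons quaternary, the crowded first [3,3] shift may be slower than fragmentation of the prenyl ether (loss of isoprene or ionisation and recombination), so that the phenol 11 is returned or the prenyl group is scrambled. The fallback sets out from 11 and comes back at 16; it makes the C8–C bond by cross‑coupling instead of rearrangement.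
- N‑Iodosuccinimide in DMF at 0 °C should iodinate C8, the only unsubstituted ring A carbon and para to the free C5 hydroxyl, to give 1-(5-hydroxy-8-iodo-7-methoxy-2,2-dimethyl-2H-chromen-6-yl)-2-[4-(methoxymethoxy)phenyl]ethane-1,2-dione F6.
- Stille coupling with tributyl(3‑methylbut‑2‑en‑1‑yl)stannane and Pd(PPh3)4 (a zerovalent palladium complex) in DMF at 90 °C should give 16.

Step 1. Acylation may occur in part at the carbon between the two hydroxyls of 1, giving the regioisomeric 2,6‑dihydroxy‑4‑methoxy ketone that is carried along or hard to remove. The fallback sets out from 2 and comes back at 3; it uses a symmetrical arene and sets the methyl ether by hydrogen‑bond control.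
- Phloroglucinol is acylated with 2 in BF3·OEt2 to give 2-(4-hydroxyphenyl)-1-(2,4,6-trihydroxyphenyl)ethan-1-one F7.
- MOMCl and i‑Pr2NEt (3.3 equiv) protect all but the hydrogen‑bonded hydroxyl to give 1-[2-hydroxy-4,6-bis(methoxymethoxy)phenyl]-2-[4-(methoxymethoxy)phenyl]ethan-1-one F8.
- MeI and K2CO3 in acetone methylate the remaining hydroxyl to give 1-[2-methoxy-4,6-bis(methoxymethoxy)phenyl]-2-[4-(methoxymethoxy)phenyl]ethan-1-one F9.
- HCl in MeOH removes the three MOM groups to give 3.

**Further compounds**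
F1 | step 5 | 1-[2-hydroxy-6-methoxy-4-(methoxymethoxy)phenyl]-2-[4-(methoxymethoxy)phenyl]ethan-1-one | COCOc1ccc(CC(=O)c2c(O)cc(OCOC)cc2OC)cc1
F2 | step 5 | 1-[2-hydroxy-6-methoxy-4-(methoxymethoxy)phenyl]-2-[4-(methoxymethoxy)phenyl]ethane-1,2-dione | COCOc1ccc(C(=O)C(=O)c2c(O)cc(OCOC)cc2OC)cc1
F3 | step 5 | 1-{2-methoxy-4-(methoxymethoxy)-6-[(3-methylbut-2-en-1-yl)oxy]phenyl}-2-[4-(methoxymethoxy)phenyl]ethane-1,2-dione | COCOc1ccc(C(=O)C(=O)c2c(OCC=C(C)C)cc(OCOC)cc2OC)cc1
F4 | step 5 | 1-[6-hydroxy-2-methoxy-4-(methoxymethoxy)-3-(3-methylbut-2-en-1-yl)phenyl]-2-[4-(methoxymethoxy)phenyl]ethane-1,2-dione | COCOc1ccc(C(=O)C(=O)c2c(O)cc(OCOC)c(CC=C(C)C)c2OC)cc1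
F5 | step 5 | 1-[4,6-dihydroxy-2-methoxy-3-(3-methylbut-2-en-1-yl)phenyl]-2-(4-hydroxyphenyl)ethane-1,2-dione | COc1c(CC=C(C)C)c(O)cc(O)c1C(=O)C(=O)c1ccc(O)cc1
F6 | step 7 | 1-(5-hydroxy-8-iodo-7-methoxy-2,2-dimethyl-2H-chromen-6-yl)-2-[4-(methoxymethoxy)phenyl]ethane-1,2-dione | COCOc1ccc(C(=O)C(=O)c2c(OC)c(I)c3OC(C)(C)C=Cc3c2O)cc1
F7 | step 1 | 2-(4-hydroxyphenyl)-1-(2,4,6-trihydroxyphenyl)ethan-1-one | Oc1ccc(CC(=O)c2c(O)cc(O)cc2O)cc1
F8 | step 1 | 1-[2-hydroxy-4,6-bis(methoxymethoxy)phenyl]-2-[4-(methoxymethoxy)phenyl]ethan-1-one | COCOc1ccc(CC(=O)c2c(O)cc(OCOC)cc2OCOC)cc1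
F9 | step 1 | 1-[2-methoxy-4,6-bis(methoxymethoxy)phenyl]-2-[4-(methoxymethoxy)phenyl]ethan-1-one | COCOc1ccc(CC(=O)c2c(OC)cc(OCOC)cc2OCOC)cc1
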